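**Retrosynthetic overview**
- The target is the acetate of an (R)-bromohydrin. The carbinol comes from catalyst-controlled reduction of a bromomethyl (Z)-enone, whose CH2Br carbon is added as bromomethyllithium to the Weinreb amide of a ring-bearing (Z)-2-methylbut-2-enoate.
- Feature on which the strategy rests: in the only ring (a cyclohexane) the CHBr carbon is bonded to the CMe2 carbon, which is bonded to the ring CH that carries the side chain and lies next to the C=CH2 carbon. The CMe2–CH ring bond is therefore the bond made when a beta-bromo tertiary cation is captured by a 2-(silylmethyl)alkene.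
- Key disconnection: that ring bond, opened to an acyclic (S)-bromo tertiary acetate carrying an allylsilane and the (Z)-enoate. The C–Br bond is made first (Shi epoxide, then bromide opening with inversion), so no electrophilic bromine is needed when the ring forms.
- Chain assembly: an eight-carbon bromo acetate alkyne (from 6-methylhept-5-en-2-one), then the silylmethyl carbon and two oxirane carbons in one carbocupration/alkylation, then three carbons by Still–Gennari olefination.
- Ring order: the single six-membered ring is closed once, in the key step, after the whole chain is in place and before the CH2Br carbon is introduced.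

Key step: step 9

Remark on the chemistry: the sense of induction in the two catalyst-controlled steps (3 and 12) is assigned from the accepted transition-state models; should either run the opposite way, the enantiomeric catalyst is used with no other change.

Step 1
Reactants: 1 6-methylhept-5-en-2-one
Product: 2 diethyl 6-methylhepta-1,5-dien-2-yl phosphate
Conditions: LiN(iPr)2, THF, −78 °C; ClP(O)(OEt)2, −78 °C to rt
Reagents that add atoms: diethyl chlorophosphate, CCOP(=O)(Cl)OCC
Why: Kinetic deprotonation at −78 °C gives the less substituted (methyl-side) enolate, which is trapped on oxygen by the chlorophosphate (enol phosphate formation).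

Step 2
Reactants: 2 diethyl 6-methylhepta-1,5-dien-2-yl phosphate
Product: 3 6-methylhept-5-en-1-yne
Conditions: LiN(iPr)2 (2.3 equiv), THF, −78 °C to rt; H2O
Reagents that add atoms: none
Why: Base-induced beta-elimination of diethyl phosphate from the terminal enol phosphate gives the terminal alkyne (enol phosphate elimination route from methyl ketones to alkynes), and the isolated trisubstituted alkene is not affected.

Step 3
Reactants: 3 6-methylhept-5-en-1-yne
Product: 4 (R)-3-(but-3-yn-1-yl)-2,2-dimethyloxirane
Conditions: 1,2:4,5-di-O-isopropylidene-β-D-erythro-2,3-hexodiulo-2,6-pyranose (D-fructose-derived Shi ketone, 0.3 equiv), KHSO5 (as Oxone), K2CO3, Bu4NHSO4, MeCN/CH2(OMe)2/aq Na2B4O7 buffer, 0 °C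
Reagents that add atoms: potassium peroxymonosulfate (KHSO5), [K+].[O-]S(=O)(=O)OO
Why: Shi asymmetric epoxidation, in which the chiral dioxirane transfers oxygen to the electron-rich trisubstituted alkene through a spiro transition state; the D-fructose-derived ketone should give the (R)-epoxide, and the alkyne is inert to the dioxirane.

Step 4
Reactants: 4 (R)-3-(but-3-yn-1-yl)-2,2-dimethyloxirane
Product: 5 (S)-3-bromo-2-methylhept-6-yn-2-ol
Conditions: Li2NiBr4 (from LiBr and NiBr2), THF, 0 °C to rt; pH 7 buffer
Reagents that add atoms: dilithium tetrabromonickelate (Li2NiBr4), [Li+].[Li+].[Ni+2].[Br-].[Br-].[Br-].[Br-]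
Why: SN2 opening of the epoxide by soft bromide at the less substituted (secondary) carbon proceeds with inversion, turning the (R)-C–O centre into the (S)-C–Br centre and leaving the tertiary alcohol; the near-neutral medium disfavours SN1 opening at the tertiary carbon.

Step 5
Reactants: 5 (S)-3-bromo-2-methylhept-6-yn-2-ol
Product: 6 (S)-3-bromo-2-methylhept-6-yn-2-yl acetate
Conditions: Ac2O, Sc(OTf)3 (2 mol %), MeCN, −20 °C
Reagents that add atoms: acetic anhydride, CC(=O)OC(C)=O
Why: Lewis acid-catalysed acylation esterifies the hindered tertiary alcohol at low temperature without base, which avoids reclosure of the bromohydrin to the epoxide; the C–Br centre is not involved.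

Step 6
Reactants: 6 (S)-3-bromo-2-methylhept-6-yn-2-yl acetate; 7 (trimethylsilyl)methylmagnesium chloride; 8 oxirane
Product: 10 (3S,6Z)-3-bromo-9-hydroxy-2-methyl-6-[(trimethylsilyl)methyl]non-6-en-2-yl acetate, via alkenylcopper 9 (not isolated)
Conditions: 7, CuBr·SMe2, Et2O/Me2S, −45 °C; 6, −25 °C; then 1-pentynyllithium, HMPA, 8, −78 to −25 °C; aq NH4Cl
Reagents that add atoms: (trimethylsilyl)methylmagnesium chloride (7), C[Si](C)(C)C[Mg]Cl; oxirane (8), C1CO1
Why: Normant-type syn-carbocupration puts CH2SiMe3 on the internal alkyne carbon and copper on the terminus on the same side, and the alkenylcopper, activated as its mixed alkynyl cuprate, opens oxirane with retention, so CH2SiMe3 ends cis to CH2CH2OH (Z by the sequence rule, the carbon chain itself running trans through the double bond); the hindered tertiary acetate and the secondary bromide should not be attacked by the organocopper at these temperatures.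

Step 7
Reactants: 10 (3S,6Z)-3-bromo-9-hydroxy-2-methyl-6-[(trimethylsilyl)methyl]non-6-en-2-yl acetate
Product: 11 (3S,6Z)-3-bromo-2-methyl-9-oxo-6-[(trimethylsilyl)methyl]non-6-en-2-yl acetate
Conditions: Dess–Martin periodinane, NaHCO3, CH2Cl2, 0 °C; crude aldehyde used at once
Reagents that add atoms: none
Why: Buffered Dess–Martin oxidation gives the beta,gamma-unsaturated aldehyde without acid or base strong enough to move the double bond into conjugation or to protodesilylate the allylsilane.

Step 8
Reactants: 11 (3S,6Z)-3-bromo-2-methyl-9-oxo-6-[(trimethylsilyl)methyl]non-6-en-2-yl acetate; 12 methyl 2-[bis(2,2,2-trifluoroethoxy)phosphoryl]propanoate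
Product: 13 methyl (2Z,5Z,9S)-10-acetoxy-9-bromo-2,10-dimethyl-6-[(trimethylsilyl)methyl]undeca-2,5-dienoate
Conditions: 12, KN(SiMe3)2, 18-crown-6, THF, −78 °C; then 11, −78 °C
Reagents that add atoms: methyl 2-[bis(2,2,2-trifluoroethoxy)phosphoryl]propanoate (12), COC(=O)C(C)P(=O)(OCC(F)(F)F)OCC(F)(F)F
Why: Still–Gennari olefination, in which the trifluoroethyl phosphonate anion with a dissociated potassium counter-ion adds and eliminates under kinetic control to give the (Z)-2-methyl enoate; at −78 °C the enolizable skipped aldehyde should be consumed before it isomerizes.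

Step 9
Reactants: 13 methyl (2Z,5Z,9S)-10-acetoxy-9-bromo-2,10-dimethyl-6-[(trimethylsilyl)methyl]undeca-2,5-dienoate
Product: 15 methyl (Z)-4-[(1R,3S)-3-bromo-2,2-dimethyl-6-methylidenecyclohexyl]-2-methylbut-2-enoate, via bromonium ion 14 (not isolated)
Conditions: SnCl4 (2.5 equiv), 2,6-di-tert-butyl-4-methylpyridine (0.5 equiv), CH2Cl2 (5 mM), −78 °C
Reagents that add atoms: none
Why: Proposed new method: SnCl4 should ionize the tertiary acetate with anchimeric help from the neighbouring bromine to give the configurationally defined bromonium ion 14 (the equivalent of a beta-bromo tertiary cation), which is opened anti at its dimethyl-substituted carbon by the alkene carbon gamma to silicon; the resulting beta-silyl cation then loses Me3Si, so the new double bond can only be the exocyclic methylene. The closest known reaction types are the enantiospecific bromonium-ion polyene cyclization started from an enantiopure bromohydrin ester and the Lewis acid-promoted epoxide- or tertiary-cation-initiated cyclizations that end on a 2-(silylmethyl)alkene; the union of a pre-formed chiral bromonium ion with an allylsilane terminator has not been shown. The cyclohexane closes in the 6-endo mode with respect to the allylsilane double bond (both alkene carbons become ring atoms), the exo alternative being disfavoured because it would give a five-membered ring and a cation without beta-silicon stabilization. The CHBr centre is not touched (its C–Br bond persists), and the new ring CH is set relative to it by a chair transition state with bromine equatorial, in which the alkene geometry (ring tether trans to the enoate-bearing CH2) places the side chain equatorial, hence cis to bromine and (R). The step needs this cis relation and no leakage of configuration at CHBr: the first is secured by the alkene geometry fixed in the syn-carbocupration, the second by forming the bromonium ion at one site only with no free electrophilic bromine (which would attack the allylsilane first) and by high dilution and low temperature, which suppress bromonium transfer between alkenes. The electron-poor (Z)-enoate is inert to the cation and to SnCl4, and the hindered pyridine removes adventitious acid that would protodesilylate the allylsilane.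

Step 10
Reactants: 15 methyl (Z)-4-[(1R,3S)-3-bromo-2,2-dimethyl-6-methylidenecyclohexyl]-2-methylbut-2-enoate
Product: 16 (Z)-4-[(1R,3S)-3-bromo-2,2-dimethyl-6-methylidenecyclohexyl]-N-methoxy-N,2-dimethylbut-2-enamide
Conditions: MeNH(OMe)·HCl, iPrMgCl, THF, −20 to 0 °C
Reagents that add atoms: N,O-dimethylhydroxylamine hydrochloride, CNOC.Cl
Why: Direct aminolysis of the methyl ester by the chloromagnesium amide of N,O-dimethylhydroxylamine (Weinreb amide formation) is an acyl substitution by a weakly basic nucleophile and should leave the (Z)-alkene, the exocyclic methylene and the neopentyl-type secondary bromide untouched.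

Step 11
Reactants: 16 (Z)-4-[(1R,3S)-3-bromo-2,2-dimethyl-6-methylidenecyclohexyl]-N-methoxy-N,2-dimethylbut-2-enamide; 17 dibromomethane
Product: 19 (Z)-1-bromo-5-[(1R,3S)-3-bromo-2,2-dimethyl-6-methylidenecyclohexyl]-3-methylpent-3-en-2-one, via lithium hemiaminal adduct 18 (not isolated)
Conditions: 17 (3 equiv), MeLi·LiBr, THF, −78 °C; aq NH4Cl at −78 °C
Reagents that add atoms: dibromomethane (17), BrCBr
Why: Bromomethyllithium, generated by bromine–lithium exchange in the presence of the amide, adds once to give the chelated tetrahedral adduct 18, which collapses to the bromomethyl ketone only on quench (carbenoid homologation of a Weinreb amide), so a second addition or conjugate addition is not expected and the ring bromide does not exchange at −78 °C.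

Step 12
Reactants: 19 (Z)-1-bromo-5-[(1R,3S)-3-bromo-2,2-dimethyl-6-methylidenecyclohexyl]-3-methylpent-3-en-2-one
Product: 20 (2R,3Z)-1-bromo-5-[(1R,3S)-3-bromo-2,2-dimethyl-6-methylidenecyclohexyl]-3-methylpent-3-en-2-ol
Conditions: (R)-1-methyl-3,3-diphenyltetrahydro-1H,3H-pyrrolo[1,2-c][1,3,2]oxazaborole ((R)-Me-CBS, 0.2 equiv), catecholborane, toluene, −78 °C
Reagents that add atoms: none
Why: Corey–Bakshi–Shibata reduction, in which the ketone binds the catalyst boron anti to its larger substituent (the alpha-branched alkenyl group, CH2Br being the smaller one as in phenacyl halides) and hydride is delivered within the complex to one carbonyl face, which with the (R)-catalyst should give the (R)-carbinol; catecholborane at −78 °C does not hydroborate the exocyclic or the trisubstituted alkene.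

Step 13
Reactants: 20 (2R,3Z)-1-bromo-5-[(1R,3S)-3-bromo-2,2-dimethyl-6-methylidenecyclohexyl]-3-methylpent-3-en-2-ol
Product: 21 (2R,3Z)-1-bromo-5-[(1R,3S)-3-bromo-2,2-dimethyl-6-methylidenecyclohexyl]-3-methylpent-3-en-2-yl acetate (CNP0136568.3)
Conditions: Ac2O, pyridine, 4-(dimethylamino)pyridine (cat.), CH2Cl2, 0 °C
Reagents that add atoms: acetic anhydride, CC(=O)OC(C)=O
Why: Acylation of the secondary alcohol under nucleophilic catalysis (DMAP-catalysed acetylation) uses a base too weak to close the bromohydrin to an epoxide and does not touch the carbinol C–O bond, so the (R) configuration is kept.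

**Compound list**
1 | 6-methylhept-5-en-2-one | CC(C)=CCCC(C)=O | starting material
2 | diethyl 6-methylhepta-1,5-dien-2-yl phosphate | C=C(CCC=C(C)C)OP(=O)(OCC)OCC | intermediate
3 | 6-methylhept-5-en-1-yne | CC(C)=CCCC#C | intermediate
4 | (R)-3-(but-3-yn-1-yl)-2,2-dimethyloxirane | CC1(C)O[C@@H]1CCC#C | intermediate
5 | (S)-3-bromo-2-methylhept-6-yn-2-ol | CC(C)(O)[C@@H](Br)CCC#C | intermediate
6 | (S)-3-bromo-2-methylhept-6-yn-2-yl acetate | CC(=O)OC(C)(C)[C@@H](Br)CCC#C | intermediate
7 | (trimethylsilyl)methylmagnesium chloride | C[Si](C)(C)C[Mg]Cl | starting material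
8 | oxirane | C1CO1 | starting material
9 | [(1Z,5S)-6-acetoxy-5-bromo-6-methyl-2-[(trimethylsilyl)methyl]hept-1-en-1-yl]copper (as its magnesium halide complex) | CC(=O)OC(C)(C)[C@@H](Br)CC/C(C[Si](C)(C)C)=C/[Cu] | intermediate
10 | (3S,6Z)-3-bromo-9-hydroxy-2-methyl-6-[(trimethylsilyl)methyl]non-6-en-2-yl acetate | CC(=O)OC(C)(C)[C@@H](Br)CC/C(C[Si](C)(C)C)=C/CCO | intermediate
11 | (3S,6Z)-3-bromo-2-methyl-9-oxo-6-[(trimethylsilyl)methyl]non-6-en-2-yl acetate | CC(=O)OC(C)(C)[C@@H](Br)CC/C(C[Si](C)(C)C)=C/CC=O | intermediate
12 | methyl 2-[bis(2,2,2-trifluoroethoxy)phosphoryl]propanoate | COC(=O)C(C)P(=O)(OCC(F)(F)F)OCC(F)(F)F | starting material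
13 | methyl (2Z,5Z,9S)-10-acetoxy-9-bromo-2,10-dimethyl-6-[(trimethylsilyl)methyl]undeca-2,5-dienoate | CC(=O)OC(C)(C)[C@@H](Br)CC/C(C[Si](C)(C)C)=C/C/C=C(/C)C(=O)OC | intermediate
14 | (S)-bromonium ion (2,2-dimethyl-3-alkylbromiranium) formed from 13 by loss of acetate | CC1(C)[Br+][C@H]1CC/C(C[Si](C)(C)C)=C/C/C=C(/C)C(=O)OC | intermediate
15 | methyl (Z)-4-[(1R,3S)-3-bromo-2,2-dimethyl-6-methylidenecyclohexyl]-2-methylbut-2-enoate | C=C1CC[C@H](Br)C(C)(C)[C@@H]1C/C=C(/C)C(=O)OC | intermediate
16 | (Z)-4-[(1R,3S)-3-bromo-2,2-dimethyl-6-methylidenecyclohexyl]-N-methoxy-N,2-dimethylbut-2-enamide | C=C1CC[C@H](Br)C(C)(C)[C@@H]1C/C=C(/C)C(=O)N(C)OC | intermediate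
17 | dibromomethane | BrCBr | starting material
18 | lithium alkoxide of the N-methoxy-N-methyl hemiaminal (tetrahedral adduct of bromomethyllithium to 16) | C=C1CC[C@H](Br)C(C)(C)[C@@H]1C/C=C(/C)C(CBr)(O[Li])N(C)OC | intermediate
19 | (Z)-1-bromo-5-[(1R,3S)-3-bromo-2,2-dimethyl-6-methylidenecyclohexyl]-3-methylpent-3-en-2-one | C=C1CC[C@H](Br)C(C)(C)[C@@H]1C/C=C(/C)C(=O)CBr | intermediate
20 | (2R,3Z)-1-bromo-5-[(1R,3S)-3-bromo-2,2-dimethyl-6-methylidenecyclohexyl]-3-methylpent-3-en-2-ol | C=C1CC[C@H](Br)C(C)(C)[C@@H]1C/C=C(/C)[C@H](CBr)O | intermediate
21 | (2R,3Z)-1-bromo-5-[(1R,3S)-3-bromo-2,2-dimethyl-6-methylidenecyclohexyl]-3-methylpent-3-en-2-yl acetate (CNP0136568.3) | C=C1CC[C@H](Br)C(C)(C)[C@@H]1C/C=C(/C)[C@H](CBr)OC(C)=O | target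

Total step count: 13
Longest linear sequence: 13 steps (1 to 21)

**Steps most likely to fail**

Step 9 (Proposed new method). The beta-bromo tertiary acetate may ionize too slowly, or the cation may be lost before ring closure through proton loss to an isopropenyl group, chloride capture, protodesilylation of the allylsilane or a boat-like closure to the trans isomer; bromonium transfer between alkenes would erode the enantiomeric purity.

Step 6. The alkenylcopper may open oxirane too slowly, so that protonation on work-up or attack of the ate complex on the tertiary acetate outruns C–C bond formation. The fallback sets out from 6 (through alkenylcopper 9) and comes back at 10. Intermediate 9 is quenched with I2 at −78 °C to give the (Z)-alkenyl iodide F1. Stille coupling with tributyl(vinyl)stannane (Pd(PPh3)4, CuI, DMF, room temperature) gives the 2-(silylmethyl)-1,3-diene F2. 9-Borabicyclo[3.3.1]nonane in THF adds to the terminal vinyl group only, giving the homoallylic borane F3, and oxidation with NaBO3·4H2O, which spares the tertiary acetate, gives 10.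

Step 12. Hydride delivery may show poor facial selectivity, because the (Z)-enone is twisted out of conjugation and CH2Br is not much smaller than the alkenyl group. The fallback sets out from 19 and comes back at 20. Reduction with NaBH4/CeCl3·7H2O in MeOH at −78 °C gives the carbinol-epimeric bromohydrin mixture F4. Acylation with vinyl acetate and Burkholderia cepacia lipase should, by the empirical size rule for lipase acylation of secondary alcohols, esterify the (S)-carbinol epimer to the (S)-acetate F5 and leave 20, which is separated by chromatography.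

**Further compounds**
F1 | step 6 | (3S,6Z)-3-bromo-7-iodo-2-methyl-6-[(trimethylsilyl)methyl]hept-6-en-2-yl acetate | CC(=O)OC(C)(C)[C@@H](Br)CC/C(C[Si](C)(C)C)=C/I
F2 | step 6 | (3S,6Z)-3-bromo-2-methyl-6-[(trimethylsilyl)methyl]nona-6,8-dien-2-yl acetate | CC(=O)OC(C)(C)[C@@H](Br)CC/C(C[Si](C)(C)C)=C/C=C
F3 | step 6 | (3S,6Z)-9-(9-borabicyclo[3.3.1]nonan-9-yl)-3-bromo-2-methyl-6-[(trimethylsilyl)methyl]non-6-en-2-yl acetate | CC(=O)OC(C)(C)[C@@H](Br)CC/C(C[Si](C)(C)C)=C/CCB1C2CCCC1CCC2
F4 | step 12 | (3Z)-1-bromo-5-[(1R,3S)-3-bromo-2,2-dimethyl-6-methylidenecyclohexyl]-3-methylpent-3-en-2-ol, mixture of (2R) and (2S) epimers | C=C1CC[C@H](Br)C(C)(C)[C@@H]1C/C=C(/C)C(CBr)O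
F5 | step 12 | (2S,3Z)-1-bromo-5-[(1R,3S)-3-bromo-2,2-dimethyl-6-methylidenecyclohexyl]-3-methylpent-3-en-2-yl acetate | C=C1CC[C@H](Br)C(C)(C)[C@@H]1C/C=C(/C)[C@@H](CBr)OC(C)=O
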